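1. If a flask holds less of one reagent than of anything that reagent can react with, I start from that reagent's balance. Here I had 0.110 M of incoming ligand against 0.22 M of starting complex and 0.220 M of protic impurity, so the ligand was the limiting reagent.

| setting | south-west | west | south | delta | gamma | beta | theta |
|---|---|---|---|---|---|---|---|
| starting complex | 0.22 M | 0.22 M | 0.22 M | 0.22 M | 0.22 M (fed, over 80 min) | 0.22 M (in portions, 4, over 80 min) | 0.22 M |
| incoming ligand | 0.50 equiv | 0.50 equiv | 0.50 equiv | 0.500 equiv | 0.500 equiv | 0.500 equiv | 0.500 equiv (fed, over 80 min) |
| protic impurity | 0.22 M | 0.15 M | 0.33 M | 0.220 M | 0.220 M | 0.220 M | 0.220 M |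
| remark | run made earlier | run made earlier | run made earlier | everything together at the start | all else is in the flask from the start; the feed brings no volume worth counting | first portion at the start, last at 80 min | all else is in the flask from the start; the feed brings no volume worth counting |
| time |  |  |  | 1.5 h | 1.5 h | 1.5 h | 1.5 h |

| run | time / min | complex with one exchanged / % | starting complex / % |
|---|---|---|---|
| south-west | 6.00 | 11.8 | 87.8 |
| south-west | 20.0 | 21.8 | 74.6 |
| south-west | 40.0 | 26.8 | 69.4 |
| south-west | 50.0 | 27.2 | 68.7 |
| west | 25.0 | 25.7 | 71.3 |
| west | 50.0 | 30.3 | 65.1 |
| west | 80.0 | 32.3 | 63.2 |
| west | 120 | 32.1 | 62.7 |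
| south | 25.0 | 21.4 | 75.4 |
| south | 50.0 | 24.4 | 72.5 |
| south | 80.0 | 25.3 | 71.8 |
| south | 120 | 25.1 | 70.1 |

(readings scatter by 0.5 percentage points)

* the best flask by amount of complex with one exchanged, in percent of the starting complex charged; "all alike" if 1.5 percentage points covers them all (delta / gamma / beta / theta / all alike)
* amount of complex with one exchanged at the end, in percent of the starting complex charged, delta
* amount of complex with one exchanged at the end, in percent of the starting complex charged, gamma
* amount of complex with one exchanged at the end, in percent of the starting complex charged, beta
* amount of complex with one exchanged at the end, in percent of the starting complex charged, theta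

- candidate steps: starting complex + incoming ligand -> leaving ligand + complex with one exchanged; protic impurity + incoming ligand -> quenched reagent; complex with one exchanged + incoming ligand <-> leaving ligand + complex with two exchanged; complex with one exchanged <-> isomer of the product

2. The south-west run has delta's recipe, so I drew delta's curve from it. Complex with one exchanged began with a slope of 0.00433 M/min over the first 6.00 min.

3. The knee lay between 20.0 min and 40.0 min, where the south-west slope was down to 5.50 × 10⁻⁴ M/min, less than at the start.

4. The south-west curve then levelled: the last interval added 0.4 percentage points, against a scatter of 0.5 points, and the last reading stood at 27.2%.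

5. At that last reading the south-west run had lost 0.0689 M of starting complex. I defined the keep factor f as the part of the lost starting complex that still stands as complex with one exchanged, and read f = 0.869; the west run reads 0.861.

6. So, taking f as the same in each flask and setting aside any ligand taken by a second exchange, I wrote the product, as a part of the complex charged, as P = f(C − Q − R)/A, with C the ligand charged, Q the quenched reagent, R the ligand remaining and A the complex charged. At a given f and R, a flask's yield thus falls as the impurity takes more ligand, and I expected gamma, which starts without starting complex, to lose more to Q than delta.

7. The forecast named delta best, with 27.5% for delta, 17.7% for gamma, 18.2% for beta and 23.7% for theta, holding that feeding the complex or adding it in portions "lets the impurity consume ligand first".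

8. The flasks gave 28.8% for delta, 16.2% for gamma, 17.7% for beta and 26.3% for theta, so delta was best, as forecast.

    starting complex + incoming ligand → leaving ligand + complex with one exchanged (k = 0.255 /M/min)
    protic impurity + incoming ligand → quenched reagent (k = 0.117 /M/min)
    complex with one exchanged + incoming ligand ⇌ leaving ligand + complex with two exchanged (K = 1.80, k = 0.0116 /M/min)
    complex with one exchanged ⇌ isomer of the product (K = 0.130, k = 0.0483 /min)

Gamma ended with 0.0672 M of quenched reagent and 1.73% of its ligand remaining, so P with the keep factor gives 16.1% for gamma, which stood at 16.2%. The neighbouring flask is gamma with 0.300 equiv of incoming ligand; it ended with 0.0413 M of quenched reagent and 1.14% of its ligand remaining, so P gives 9.46%, and that flask held 9.53% of complex with one exchanged.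

The numbers in the tables come from a simulation on assumed constants, noise included.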